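**Plan**

1. Numbering is that of a germacranolide (C15 = CHO on C4, epoxide C1–C10, OH on C2, tiglate on C8, lactone O on C6, ring fusion C7). The retrosynthesis turns the C15 formyl into a C4=C15 exocyclic methylene and the epoxide into the E‑C1=C10 alkene, then cuts the C2–C3 ring bond to give the seco enal/allylic chloride 20. It then cuts the lactone bonds C6–C7 and O–C12 to give aldehyde 4 and allylboronate 14; the tiglate is an ester cut.
2. Enabling feature: with C15 as a methylene, C2(OH)–C3H2–C4(=C15H2) in the ten‑membered ring is a homoallylic alcohol, and C2 is allylic to C1=C10. C2 can therefore be an enal carbonyl and C3 the terminus of a 2‑substituted allyl metal, while the E‑C1=C10 bond and the trans‑fused lactone at C6–C7 pre‑organise the two arms.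
3. Forward: dimethyl itaconate gives 4 in 3 steps and E‑enynol 5 gives Z‑allylboronate 14 in 5 steps. Allylboration–lactonisation joins them and forms the lactone ring first (16); desilylation, allylic oxidation and tigloylation give 20. Macro‑allylation with CrCl2 then closes the carbocycle (22), and epoxidation, hydroboration–oxidation and alcohol oxidation finish the route.
4. Stereochemistry: C8 comes from a catalytic asymmetric alkynylation. C7 and C6 come from the chair allylboration (Z‑boronate gives the trans lactone; the C8 silyloxy centre controls the face). C2 is set in the ring closure by substrate control, C1/C10 by hydroxyl‑directed epoxidation of the E‑alkene, and C4 by hydroboration of the exocyclic alkene on the macrocycle.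

Key step: step 13

Remark: germacranolide numbering is used for the ring compounds, so the target is 1R,2S,4S,6R,7S,8S,10R; (R,R)‑ProPhenol is assumed to give the 4S alcohol 10, otherwise its enantiomer is used.

**Route**

Step 1
Reactants: 1 dimethyl itaconate (dimethyl 2‑methylidenebutanedioate)
Product: 2 2‑methylidenebutane‑1,4‑diol
Conditions: DIBAL‑H (4.5 equiv), CH2Cl2, −78 → 0 °C; aq. potassium sodium tartrate
Reagents that add atoms: none
Why: Ester reduction with DIBAL‑H, which reduces the conjugated ester 1,2 to the allylic alcohol and the saturated ester to the primary alcohol and leaves the 1,1‑disubstituted alkene alone.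

Step 2
Reactants: 2 2‑methylidenebutane‑1,4‑diol
Product: 3 3‑(chloromethyl)but‑3‑en‑1‑ol
Conditions: NCS, Me2S, CH2Cl2, −20 → 0 °C
Reagents that add atoms: N‑chlorosuccinimide, O=C1CCC(=O)N1Cl
Why: Corey–Kim chlorination converts only the allylic alcohol into the chloride, because the alkoxysulfonium salt of the saturated alcohol is not displaced at low temperature and reverts on work‑up.

Step 3
Reactants: 3 3‑(chloromethyl)but‑3‑en‑1‑ol
Product: 4 3‑(chloromethyl)but‑3‑enal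
Conditions: Dess–Martin periodinane, NaHCO3, CH2Cl2, 0 °C; used crude
Reagents that add atoms: none
Why: Dess–Martin oxidation under buffered, non‑basic conditions should give the β,γ‑unsaturated aldehyde without migration of the double bond into conjugation.

Step 4
Reactants: 5 (2E)‑3‑methylpent‑2‑en‑4‑yn‑1‑ol
Product: 6 tert‑butyl(dimethyl){[(2E)‑3‑methylpent‑2‑en‑4‑yn‑1‑yl]oxy}silane
Conditions: TBSCl, imidazole, DMF, 23 °C
Reagents that add atoms: tert‑butyldimethylsilyl chloride, CC(C)(C)[Si](C)(C)Cl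
Why: Standard silylation of the primary alcohol; the E geometry of the later C1=C10 bond is bought with the starting material.

Step 5
Reactants: 6 tert‑butyl(dimethyl){[(2E)‑3‑methylpent‑2‑en‑4‑yn‑1‑yl]oxy}silane
Product: 8 (3E)‑5‑{[tert‑butyl(dimethyl)silyl]oxy}‑3‑methylpent‑3‑enal, via dienylborane 7 (not isolated)
Conditions: Cy2BH (from BH3·SMe2 and cyclohexene, 1.1 equiv), THF, 0 °C; then Na2HPO4/NaH2PO4 buffer (pH 7), 30% H2O2, 0 °C; used crude
Reagents that add atoms: hydrogen peroxide, OO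
Why: Anti‑Markovnikov monohydroboration of the terminal alkyne by a bulky dialkylborane (Brown hydroboration) and buffered oxidation of the alkenylborane; kinetic α‑protonation of the dienol should give the β,γ‑unsaturated aldehyde.

Step 6
Reactants: 8 (3E)‑5‑{[tert‑butyl(dimethyl)silyl]oxy}‑3‑methylpent‑3‑enal; 9 methyl propiolate
Product: 10 methyl (4S,6E)‑8‑{[tert‑butyl(dimethyl)silyl]oxy}‑4‑hydroxy‑6‑methyloct‑6‑en‑2‑ynoate
Conditions: Me2Zn (3 equiv), (R,R)‑ProPhenol (20 mol%), Ph3PO (40 mol%), toluene, 4 °C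
Reagents that add atoms: none
Why: Zinc–ProPhenol‑catalysed asymmetric alkynylation of an aldehyde, in which the chiral catalyst formed from Me2Zn and the ligand delivers the zinc propiolate to one face of the formyl group and so sets C8 (4S in 10).

Step 7
Reactants: 10 methyl (4S,6E)‑8‑{[tert‑butyl(dimethyl)silyl]oxy}‑4‑hydroxy‑6‑methyloct‑6‑en‑2‑ynoate
Product: 11 methyl (4S,6E)‑4,8‑bis{[tert‑butyl(dimethyl)silyl]oxy}‑6‑methyloct‑6‑en‑2‑ynoate
Conditions: TBSOTf, 2,6‑lutidine, CH2Cl2, −78 °C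
Reagents that add atoms: tert‑butyldimethylsilyl triflate, CC(C)(C)[Si](C)(C)OS(=O)(=O)C(F)(F)F
Why: Silylation of the propargylic alcohol gives a bulky ether that withstands the aluminium hydride and later steers the facial selectivity of step 9.

Step 8
Reactants: 11 methyl (4S,6E)‑4,8‑bis{[tert‑butyl(dimethyl)silyl]oxy}‑6‑methyloct‑6‑en‑2‑ynoate; 12 2‑(iodomethyl)‑4,4,5,5‑tetramethyl‑1,3,2‑dioxaborolane
Product: 14 methyl (2Z,4S,6E)‑4,8‑bis{[tert‑butyl(dimethyl)silyl]oxy}‑6‑methyl‑2‑[(4,4,5,5‑tetramethyl‑1,3,2‑dioxaborolan‑2‑yl)methyl]octa‑2,6‑dienoate, via vinylalane 13 (not isolated)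
Conditions: DIBAL‑H (1.2 equiv), HMPA, THF, 0 °C; then 12 (1.5 equiv), 0 → 23 °C
Reagents that add atoms: none
Why: Conjugate syn‑hydroalumination of the ynoate by DIBAL‑H/HMPA gives the α‑aluminio acrylate with H and Al cis, and its C‑alkylation by the iodomethylboronate with retention should give the Z 2‑alkoxycarbonyl allylboronate (C8 chain cis to the ester).

Step 9
Reactants: 14 methyl (2Z,4S,6E)‑4,8‑bis{[tert‑butyl(dimethyl)silyl]oxy}‑6‑methyl‑2‑[(4,4,5,5‑tetramethyl‑1,3,2‑dioxaborolan‑2‑yl)methyl]octa‑2,6‑dienoate; 4 3‑(chloromethyl)but‑3‑enal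
Product: 16 (4S,5R)‑4‑[(1S,3E)‑1,5‑bis{[tert‑butyl(dimethyl)silyl]oxy}‑3‑methylpent‑3‑en‑1‑yl]‑5‑[2‑(chloromethyl)prop‑2‑en‑1‑yl]‑3‑methylideneoxolan‑2‑one, via hydroxy ester 15 (not isolated)
Conditions: Sc(OTf)3 (10 mol%), toluene, −20 → 23 °C; then p‑TsOH·H2O (5 mol%), CH2Cl2, 23 °C
Reagents that add atoms: none
Why: Lewis‑acid‑catalysed tandem allylboration–lactonisation of a 2‑alkoxycarbonyl allylboronate through a closed chair transition state: the Z boronate places the C8 chain equatorial and gives the anti adduct, hence the trans lactone (C6 R), and with H8 held in the alkene plane by A(1,3) strain to the cis ester the aldehyde should add anti to the C–OSi bond (Felkin–Anh‑type induction), which sets C7.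

Step 10
Reactants: 16 (4S,5R)‑4‑[(1S,3E)‑1,5‑bis{[tert‑butyl(dimethyl)silyl]oxy}‑3‑methylpent‑3‑en‑1‑yl]‑5‑[2‑(chloromethyl)prop‑2‑en‑1‑yl]‑3‑methylideneoxolan‑2‑one
Product: 17 (4R,5R)‑5‑[2‑(chloromethyl)prop‑2‑en‑1‑yl]‑4‑[(1S,3E)‑1,5‑dihydroxy‑3‑methylpent‑3‑en‑1‑yl]‑3‑methylideneoxolan‑2‑one
Conditions: HF (48% aq.), MeCN, 0 → 23 °C
Reagents that add atoms: none
Why: Acidic fluoride desilylation removes both silyl ethers without base, so the allylic chloride, the α‑methylene lactone and the position of the lactone (no migration to O8) should be kept.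

Step 11
Reactants: 17 (4R,5R)‑5‑[2‑(chloromethyl)prop‑2‑en‑1‑yl]‑4‑[(1S,3E)‑1,5‑dihydroxy‑3‑methylpent‑3‑en‑1‑yl]‑3‑methylideneoxolan‑2‑one
Product: 18 (2E,5S)‑5‑{(2R,3R)‑2‑[2‑(chloromethyl)prop‑2‑en‑1‑yl]‑4‑methylidene‑5‑oxooxolan‑3‑yl}‑5‑hydroxy‑3‑methylpent‑2‑enal
Conditions: MnO2 (20 equiv), CH2Cl2, 23 °C
Reagents that add atoms: none
Why: Allylic oxidation with MnO2 converts only the primary allylic alcohol into the E‑enal; the secondary C8 hydroxyl is not allylic and is inert.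

Step 12
Reactants: 18 (2E,5S)‑5‑{(2R,3R)‑2‑[2‑(chloromethyl)prop‑2‑en‑1‑yl]‑4‑methylidene‑5‑oxooxolan‑3‑yl}‑5‑hydroxy‑3‑methylpent‑2‑enal; 19 tiglic acid [(2E)‑2‑methylbut‑2‑enoic acid]
Product: 20 (1S,3E)‑1‑{(2R,3R)‑2‑[2‑(chloromethyl)prop‑2‑en‑1‑yl]‑4‑methylidene‑5‑oxooxolan‑3‑yl}‑3‑methyl‑5‑oxopent‑3‑en‑1‑yl (2E)‑2‑methylbut‑2‑enoate
Conditions: 2,4,6‑trichlorobenzoyl chloride, Et3N, DMAP, toluene, 0 → 23 °C
Reagents that add atoms: none
Why: Yamaguchi esterification through the mixed anhydride acylates the hindered secondary alcohol, and the E (tiglate) geometry is the thermodynamic one and should be retained.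

Step 13
Reactants: 20 (1S,3E)‑1‑{(2R,3R)‑2‑[2‑(chloromethyl)prop‑2‑en‑1‑yl]‑4‑methylidene‑5‑oxooxolan‑3‑yl}‑3‑methyl‑5‑oxopent‑3‑en‑1‑yl (2E)‑2‑methylbut‑2‑enoate
Product: 22 (1(10)E,2S,6R,7S,8S)‑2‑hydroxy‑8‑[(2E)‑2‑methylbut‑2‑enoyloxy]germacra‑1(10),4(15),11(13)‑trien‑12,6‑olide, via allylchromium species 21 (not isolated)
Conditions: CrCl2 (8 equiv), THF–DMF 4:1, 23 °C; 20 added by syringe pump over 12 h (final 0.003 M); aq. NH4Cl
Reagents that add atoms: none
Why: CrCl2 (divalent chromium, two equivalents per C–Cl bond) reduces the allylic chloride by two single‑electron transfers to the trivalent allylchromium species 21, which adds 1,2 to the enal carbonyl through a six‑membered chair‑like Zimmerman–Traxler transition state and gives, after hydrolysis of the chromium alkoxide, the homoallylic alcohol 22. The closest known reaction type is the intramolecular Nozaki–Hiyama–Kishi allylation, which has closed ten‑ and fourteen‑membered terpenoid carbocycles from ω‑formyl allylic halides. The ten‑membered carbocycle closes in a 10‑exo‑trig mode (C3 on the formyl carbon C2), helped by the trans‑fused lactone, which already ties C6 to C7, and by the rigid E‑C1=C10 enal. The one new stereocentre, C2, is under substrate control: the chromium‑bound oxygen has to sit on the outside of the nascent ring, the s‑trans enal keeps H2 in the alkene plane next to the C10 methyl (A(1,3) strain), and the trans lactone with its C8 ester biases the chain so that the Si face of the formyl group should be presented to C3, which gives 2S. Chemoselectivity (formyl group over lactone, tiglate and both conjugated alkenes) follows from the oxophilic, weakly basic allylchromium reagent, which does not add in a conjugate sense, and regioselectivity is no issue because either terminus of the 2‑substituted allyl unit gives the same product. High dilution and slow addition are needed to hold oligomerisation back.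

Step 14
Reactants: 22 (1(10)E,2S,6R,7S,8S)‑2‑hydroxy‑8‑[(2E)‑2‑methylbut‑2‑enoyloxy]germacra‑1(10),4(15),11(13)‑trien‑12,6‑olide
Product: 23 (1R,2S,6R,7S,8S,10R)‑1,10‑epoxy‑2‑hydroxy‑8‑[(2E)‑2‑methylbut‑2‑enoyloxy]germacra‑4(15),11(13)‑dien‑12,6‑olide
Conditions: VO(acac)2 (5 mol%), t‑BuOOH (1.5 equiv, decane solution), CH2Cl2, 0 °C
Reagents that add atoms: tert‑butyl hydroperoxide, CC(C)(C)OO
Why: Vanadium‑catalysed hydroxyl‑directed epoxidation touches only the allylic alcohol alkene; A(1,3) strain with the C10 methyl keeps H2 in the alkene plane and the 2‑OH on the outer face of the E‑cycloalkene, so oxygen should be delivered syn to the hydroxyl from the periphery to give the threo 1R,10R epoxy alcohol.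

Step 15
Reactants: 23 (1R,2S,6R,7S,8S,10R)‑1,10‑epoxy‑2‑hydroxy‑8‑[(2E)‑2‑methylbut‑2‑enoyloxy]germacra‑4(15),11(13)‑dien‑12,6‑olide
Product: 25 (1R,2S,4S,6R,7S,8S,10R)‑1,10‑epoxy‑2,15‑dihydroxy‑8‑[(2E)‑2‑methylbut‑2‑enoyloxy]germacr‑11(13)‑en‑12,6‑olide, via alkylborane 24 (not isolated)
Conditions: 9‑BBN (2.5 equiv), THF, 0 → 23 °C; then Na2HPO4/NaH2PO4 buffer (pH 7), 30% H2O2, 0 °C
Reagents that add atoms: hydrogen peroxide, OO
Why: Anti‑Markovnikov Brown hydroboration–oxidation, in which 9‑BBN should react with the electron‑rich 1,1‑disubstituted C4=C15 alkene far faster than with the electron‑poor lactone methylene or the trisubstituted tiglate; syn addition from the more open face of the exocyclic alkene is expected, but not secured, to put C15 trans to the C2 oxygen (4S).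

Step 16
Reactants: 25 (1R,2S,4S,6R,7S,8S,10R)‑1,10‑epoxy‑2,15‑dihydroxy‑8‑[(2E)‑2‑methylbut‑2‑enoyloxy]germacr‑11(13)‑en‑12,6‑olide
Product: 26 (1R,2S,4S,6R,7S,8S,10R)‑1,10‑epoxy‑2‑hydroxy‑15‑oxo‑8‑[(2E)‑2‑methylbut‑2‑enoyloxy]germacr‑11(13)‑en‑12,6‑olide (CNP0307768.2)
Conditions: TEMPO (10 mol%), PhI(OAc)2 (1.2 equiv), CH2Cl2, 23 °C
Reagents that add atoms: none
Why: TEMPO/PhI(OAc)2 oxidation is selective for the primary alcohol over the secondary 2‑OH and stops at the aldehyde, which should not close to a lactol because C15 and the 2‑OH are trans on the ring.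

**Compound list**

1 | dimethyl itaconate | C=C(CC(=O)OC)C(=O)OC | starting material
2 | 2‑methylidenebutane‑1,4‑diol | C=C(CO)CCO | intermediate
3 | 3‑(chloromethyl)but‑3‑en‑1‑ol | C=C(CCl)CCO | intermediate
4 | 3‑(chloromethyl)but‑3‑enal | C=C(CCl)CC=O | intermediate
5 | (2E)‑3‑methylpent‑2‑en‑4‑yn‑1‑ol | C#C/C(C)=C/CO | starting material
6 | tert‑butyl(dimethyl){[(2E)‑3‑methylpent‑2‑en‑4‑yn‑1‑yl]oxy}silane | C#C/C(C)=C/CO[Si](C)(C)C(C)(C)C | intermediate
7 | dicyclohexyl[(1E,3E)‑5‑{[tert‑butyl(dimethyl)silyl]oxy}‑3‑methylpenta‑1,3‑dien‑1‑yl]borane | C1CCCCC1B(/C=C/C(C)=C/CO[Si](C)(C)C(C)(C)C)C1CCCCC1 | intermediate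
8 | (3E)‑5‑{[tert‑butyl(dimethyl)silyl]oxy}‑3‑methylpent‑3‑enal | O=CC/C(C)=C/CO[Si](C)(C)C(C)(C)C | intermediate
9 | methyl propiolate | C#CC(=O)OC | starting material
10 | methyl (4S,6E)‑8‑{[tert‑butyl(dimethyl)silyl]oxy}‑4‑hydroxy‑6‑methyloct‑6‑en‑2‑ynoate | COC(=O)C#C[C@@H](O)C/C(C)=C/CO[Si](C)(C)C(C)(C)C | intermediate
11 | methyl (4S,6E)‑4,8‑bis{[tert‑butyl(dimethyl)silyl]oxy}‑6‑methyloct‑6‑en‑2‑ynoate | COC(=O)C#C[C@@H](O[Si](C)(C)C(C)(C)C)C/C(C)=C/CO[Si](C)(C)C(C)(C)C | intermediate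
12 | 2‑(iodomethyl)‑4,4,5,5‑tetramethyl‑1,3,2‑dioxaborolane | ICB1OC(C)(C)C(C)(C)O1 | starting material
13 | methyl (2E,4S,6E)‑2‑[bis(2‑methylpropyl)alumanyl]‑4,8‑bis{[tert‑butyl(dimethyl)silyl]oxy}‑6‑methylocta‑2,6‑dienoate (vinylalane) | COC(=O)/C([Al](CC(C)C)CC(C)C)=C\[C@@H](O[Si](C)(C)C(C)(C)C)C/C(C)=C/CO[Si](C)(C)C(C)(C)C | intermediate
14 | methyl (2Z,4S,6E)‑4,8‑bis{[tert‑butyl(dimethyl)silyl]oxy}‑6‑methyl‑2‑[(4,4,5,5‑tetramethyl‑1,3,2‑dioxaborolan‑2‑yl)methyl]octa‑2,6‑dienoate | COC(=O)/C(CB1OC(C)(C)C(C)(C)O1)=C\[C@@H](O[Si](C)(C)C(C)(C)C)C/C(C)=C/CO[Si](C)(C)C(C)(C)C | intermediate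
15 | methyl (3S,4R)‑3‑[(1S,3E)‑1,5‑bis{[tert‑butyl(dimethyl)silyl]oxy}‑3‑methylpent‑3‑en‑1‑yl]‑6‑(chloromethyl)‑4‑hydroxy‑2‑methylidenehept‑6‑enoate | COC(=O)C(=C)[C@@H]([C@H](O)CC(=C)CCl)[C@@H](O[Si](C)(C)C(C)(C)C)C/C(C)=C/CO[Si](C)(C)C(C)(C)C | intermediate
16 | (4S,5R)‑4‑[(1S,3E)‑1,5‑bis{[tert‑butyl(dimethyl)silyl]oxy}‑3‑methylpent‑3‑en‑1‑yl]‑5‑[2‑(chloromethyl)prop‑2‑en‑1‑yl]‑3‑methylideneoxolan‑2‑one | C=C1C(=O)O[C@H](CC(=C)CCl)[C@H]1[C@@H](O[Si](C)(C)C(C)(C)C)C/C(C)=C/CO[Si](C)(C)C(C)(C)C | intermediate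
17 | (4R,5R)‑5‑[2‑(chloromethyl)prop‑2‑en‑1‑yl]‑4‑[(1S,3E)‑1,5‑dihydroxy‑3‑methylpent‑3‑en‑1‑yl]‑3‑methylideneoxolan‑2‑one | C=C1C(=O)O[C@H](CC(=C)CCl)[C@H]1[C@@H](O)C/C(C)=C/CO | intermediate
18 | (2E,5S)‑5‑{(2R,3R)‑2‑[2‑(chloromethyl)prop‑2‑en‑1‑yl]‑4‑methylidene‑5‑oxooxolan‑3‑yl}‑5‑hydroxy‑3‑methylpent‑2‑enal | C=C1C(=O)O[C@H](CC(=C)CCl)[C@H]1[C@@H](O)C/C(C)=C/C=O | intermediate
19 | tiglic acid, (2E)‑2‑methylbut‑2‑enoic acid | OC(=O)/C(C)=C/C | starting material
20 | (1S,3E)‑1‑{(2R,3R)‑2‑[2‑(chloromethyl)prop‑2‑en‑1‑yl]‑4‑methylidene‑5‑oxooxolan‑3‑yl}‑3‑methyl‑5‑oxopent‑3‑en‑1‑yl (2E)‑2‑methylbut‑2‑enoate | C=C1C(=O)O[C@H](CC(=C)CCl)[C@H]1[C@@H](OC(=O)/C(C)=C/C)C/C(C)=C/C=O | intermediate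
21 | trivalent allylchromium dichloride of 20 (CrCl2 in place of Cl) | C=C1C(=O)O[C@H](CC(=C)C[Cr](Cl)Cl)[C@H]1[C@@H](OC(=O)/C(C)=C/C)C/C(C)=C/C=O | intermediate
22 | (1(10)E,2S,6R,7S,8S)‑2‑hydroxy‑8‑[(2E)‑2‑methylbut‑2‑enoyloxy]germacra‑1(10),4(15),11(13)‑trien‑12,6‑olide | C=C1C(=O)O[C@@H]2CC(=C)C[C@H](O)/C=C(C)/C[C@H](OC(=O)/C(C)=C/C)[C@@H]12 | intermediate
23 | (1R,2S,6R,7S,8S,10R)‑1,10‑epoxy‑2‑hydroxy‑8‑[(2E)‑2‑methylbut‑2‑enoyloxy]germacra‑4(15),11(13)‑dien‑12,6‑olide | C=C1C(=O)O[C@@H]2CC(=C)C[C@H](O)[C@H]3O[C@]3(C)C[C@H](OC(=O)/C(C)=C/C)[C@@H]12 | intermediate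
24 | C15 B‑alkyl‑9‑BBN adduct of 23 with the 2‑oxygen as its 9‑BBN borinate | C=C1C(=O)O[C@@H]2C[C@@H](CB5C6CCCC5CCC6)C[C@H](OB7C8CCCC7CCC8)[C@H]3O[C@]3(C)C[C@H](OC(=O)/C(C)=C/C)[C@@H]12 | intermediate
25 | (1R,2S,4S,6R,7S,8S,10R)‑1,10‑epoxy‑2,15‑dihydroxy‑8‑[(2E)‑2‑methylbut‑2‑enoyloxy]germacr‑11(13)‑en‑12,6‑olide | C=C1C(=O)O[C@@H]2C[C@@H](CO)C[C@H](O)[C@H]3O[C@]3(C)C[C@H](OC(=O)/C(C)=C/C)[C@@H]12 | intermediate
26 | (1R,2S,4S,6R,7S,8S,10R)‑1,10‑epoxy‑2‑hydroxy‑15‑oxo‑8‑[(2E)‑2‑methylbut‑2‑enoyloxy]germacr‑11(13)‑en‑12,6‑olide (CNP0307768.2) | C=C1C(=O)O[C@@H]2C[C@@H](C=O)C[C@H](O)[C@H]3O[C@]3(C)C[C@H](OC(=O)/C(C)=C/C)[C@@H]12 | target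

**Count and risks**

Total step count: 16. Longest linear sequence: 13 steps (steps 4 to 16, from 5); steps 1 to 3 are the side branch to 4.

Steps most likely to fail:

1. Step 13 (ring closure). The formyl group may be attacked on its Re face, which gives the 2R carbinol, and intermolecular addition may compete with closure of the strained ring. The fallback sets out from 20. The chromium‑mediated closure is accepted without stereocontrol, and the 2R epimer of 22 F1, alone or mixed with 22, is oxidised with MnO2 in CH2Cl2 to the macrocyclic enone F2. F2 is reduced with (R)‑2‑methyl‑CBS‑oxazaborolidine and catecholborane in toluene at −78 °C (Corey–Bakshi–Shibata reduction, alkenyl side as the large group), so that C2 is set by the reagent. The route is rejoined at 22.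

2. Step 15 (hydroboration). The borane may add to the face of the exocyclic alkene that puts C15 cis to the C2 oxygen, since nothing in the substrate clearly secures the facial sense. The fallback sets out from 23. Silylation with Et3SiCl and imidazole gives the 2‑O‑triethylsilyl ether F3. 9‑BBN gives the alkylborane F4, and buffered H2O2 gives the primary alcohol F5 as a mixture of C4 epimers. Dess–Martin oxidation gives the aldehyde F6 as the epimer mixture. With the 2‑oxygen blocked, F6 is equilibrated through its enol with Et3N in CH2Cl2 and separated, with recycling of the unwanted epimer, to the aldehyde with the C4 configuration of the target F7. HF·pyridine in THF removes the silyl group, and the route is rejoined at 26.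

3. Step 9 (allylboration–lactonisation). The aldehyde may add syn instead of anti to the C8 silyloxy group, which would invert C6 and C7 relative to C8. The fallback sets out from 8 and 9. Alkynylation with (S,S)‑ProPhenol and Me2Zn gives the 4R alcohol F8, and TBSOTf gives the bis‑silyl ether F9. DIBAL‑H/HMPA gives the vinylalane F10, and alkylation with 12 gives the enantiomeric Z‑allylboronate F11. Allylboration of 4, now syn to the silyloxy group, gives the hydroxy ester F12 and after lactonisation the lactone F13, which has C6 and C7 as in the target and C8 inverted. HF in MeCN gives the diol F14, and MnO2 gives the hydroxy enal F15. A Mitsunobu esterification with 19 (PPh3, DIAD, toluene, 0 °C) inverts C8 and gives 20, where the route is rejoined.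

**Further compounds**

F1 | step 13 | 2R epimer of 22 | C=C1C(=O)O[C@@H]2CC(=C)C[C@@H](O)/C=C(C)/C[C@H](OC(=O)/C(C)=C/C)[C@@H]12
F2 | step 13 | (1(10)E,6R,7S,8S)‑2‑oxo‑8‑[(2E)‑2‑methylbut‑2‑enoyloxy]germacra‑1(10),4(15),11(13)‑trien‑12,6‑olide | C=C1C(=O)O[C@@H]2CC(=C)CC(=O)/C=C(C)/C[C@H](OC(=O)/C(C)=C/C)[C@@H]12
F3 | step 15 | 2‑O‑triethylsilyl ether of 23 | C=C1C(=O)O[C@@H]2CC(=C)C[C@H](O[Si](CC)(CC)CC)[C@H]3O[C@]3(C)C[C@H](OC(=O)/C(C)=C/C)[C@@H]12
F4 | step 15 | C15 B‑alkyl‑9‑BBN adduct of F3 (C4 epimers) | C=C1C(=O)O[C@@H]2CC(CB5C6CCCC5CCC6)C[C@H](O[Si](CC)(CC)CC)[C@H]3O[C@]3(C)C[C@H](OC(=O)/C(C)=C/C)[C@@H]12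
F5 | step 15 | 2‑O‑triethylsilyl ether of the 15‑alcohol (C4 epimers) | C=C1C(=O)O[C@@H]2CC(CO)C[C@H](O[Si](CC)(CC)CC)[C@H]3O[C@]3(C)C[C@H](OC(=O)/C(C)=C/C)[C@@H]12
F6 | step 15 | 2‑O‑triethylsilyl ether of the 15‑aldehyde (C4 epimers) | C=C1C(=O)O[C@@H]2CC(C=O)C[C@H](O[Si](CC)(CC)CC)[C@H]3O[C@]3(C)C[C@H](OC(=O)/C(C)=C/C)[C@@H]12
F7 | step 15 | 2‑O‑triethylsilyl ether of 26 (C4 as in the target) | C=C1C(=O)O[C@@H]2C[C@@H](C=O)C[C@H](O[Si](CC)(CC)CC)[C@H]3O[C@]3(C)C[C@H](OC(=O)/C(C)=C/C)[C@@H]12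
F8 | step 9 | methyl (4R,6E)‑8‑{[tert‑butyl(dimethyl)silyl]oxy}‑4‑hydroxy‑6‑methyloct‑6‑en‑2‑ynoate | COC(=O)C#C[C@H](O)C/C(C)=C/CO[Si](C)(C)C(C)(C)C
F9 | step 9 | methyl (4R,6E)‑4,8‑bis{[tert‑butyl(dimethyl)silyl]oxy}‑6‑methyloct‑6‑en‑2‑ynoate | COC(=O)C#C[C@H](O[Si](C)(C)C(C)(C)C)C/C(C)=C/CO[Si](C)(C)C(C)(C)C
F10 | step 9 | enantiomer of vinylalane 13 | COC(=O)/C([Al](CC(C)C)CC(C)C)=C\[C@H](O[Si](C)(C)C(C)(C)C)C/C(C)=C/CO[Si](C)(C)C(C)(C)C
F11 | step 9 | enantiomer of allylboronate 14 (2Z,4R,6E) | COC(=O)/C(CB1OC(C)(C)C(C)(C)O1)=C\[C@H](O[Si](C)(C)C(C)(C)C)C/C(C)=C/CO[Si](C)(C)C(C)(C)C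
F12 | step 9 | epimer of hydroxy ester 15 at the silyloxy carbon C8 | COC(=O)C(=C)[C@@H]([C@H](O)CC(=C)CCl)[C@H](O[Si](C)(C)C(C)(C)C)C/C(C)=C/CO[Si](C)(C)C(C)(C)C
F13 | step 9 | epimer of lactone 16 at the silyloxy carbon C8 | C=C1C(=O)O[C@H](CC(=C)CCl)[C@H]1[C@H](O[Si](C)(C)C(C)(C)C)C/C(C)=C/CO[Si](C)(C)C(C)(C)C
F14 | step 9 | epimer of diol 17 at the carbinol carbon C8 | C=C1C(=O)O[C@H](CC(=C)CCl)[C@H]1[C@H](O)C/C(C)=C/CO
F15 | step 9 | epimer of hydroxy enal 18 at the carbinol carbon C8 | C=C1C(=O)O[C@H](CC(=C)CCl)[C@H]1[C@H](O)C/C(C)=C/C=O
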